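Everything rests on seeing the carboxyl carbon on C1 of the cyclohexane and O1 of the chromene, bonded to quaternary C2, as the two ends of a Baeyer–Villiger lactone. Joining them gives a trans-decalone built on (R)-carvone, whose stereocentre and isopropenyl group become C2 and the gem-dimethyl carbon C3 of the cyclohexane. The key step is an iron-hydride HAT radical cyclisation: the isopropenyl group becomes a tertiary radical that closes the cyclohexane at C3–C4 onto a temporary 2-sulfonylallyl arm, creating the quaternary carbon and the trans ring fusion in one operation. Its precursor is trans-6-[2-(phenylsulfonyl)allyl]carvone; the temporary ketone ring is opened later and the sulfone removed.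

Key step: step 2

Remark: the sulfone-bearing carbon of 5 to 8 forms as a mixture of epimers that is carried on unseparated, because step 5 removes it; compounds 2 and 12 and the ethynylbenziodoxolone reagent are taken as commercial.

Step 1
Reactants: 1 (R)-(−)-carvone; 2 2,3-bis(phenylsulfonyl)prop-1-ene
Product: 4 (5R,6S)-2-methyl-6-[2-(phenylsulfonyl)prop-2-en-1-yl]-5-(prop-1-en-2-yl)cyclohex-2-en-1-one, via carvone lithium dienolate 3 (not isolated)
Conditions: LDA, THF, −78 °C; then 2, −78 to −30 °C; dilute HCl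
Reagents that add atoms: none
Why: LDA removes the α′-proton at C6 under kinetic control and the cross-conjugated enolate 3 attacks the vinyl sulfone of 2 with loss of benzenesulfinate (conjugate addition–elimination, a formal SN2′ allylation), the electrophile entering anti to the neighbouring isopropenyl group, which sets the new C6 centre trans to C5 by substrate control.

Step 2
Reactants: 4 (5R,6S)-2-methyl-6-[2-(phenylsulfonyl)prop-2-en-1-yl]-5-(prop-1-en-2-yl)cyclohex-2-en-1-one
Product: 5 (4aR,8aS)-2,5,5-trimethyl-7-(phenylsulfonyl)-4a,5,6,7,8,8a-hexahydronaphthalen-1(4H)-one (trans-fused, epimers at C7)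
Conditions: Fe(acac)3 (cat.), PhSiH3, EtOH/ethylene glycol, 0.01 M, 60 °C
Reagents that add atoms: none
Why: Fe(acac)3 and PhSiH3 generate an iron hydride that transfers H• to the terminal CH2 of the isopropenyl group (Markovnikov MHAT), so that this CH2 becomes the second methyl group and a tertiary radical sits on the future C3 of the cyclohexane; the radical adds to the unsubstituted terminus of the vinyl sulfone (future C4), and the α-sulfonyl radical is reduced by Fe(II) and protonated by ethanol. The closest known reaction type is the iron-catalysed reductive olefin coupling (HAT-initiated Giese reaction) in its intramolecular form. The single ring that closes does so 6-endo-trig, because the sulfonyl group makes the terminal alkene carbon the electrophilic site and leaves 5-exo attack at the substituted carbon without stabilisation. No lasting stereocentre is created: the 5,6-trans relationship of 4 translates directly into the trans ring fusion, and the sulfone-bearing carbon forms as an epimer mixture that step 5 erases. The step needs hydrogen-atom transfer to the isopropenyl group only, which the electron-rich 1,1-disubstituted alkene secures over the two electron-poor alkenes (enone, vinyl sulfone), and it needs ring closure to outrun reduction of the radical and intermolecular addition to the enone, which the tethered acceptor and high dilution secure.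

Step 3
Reactants: 5 (4aR,8aS)-2,5,5-trimethyl-7-(phenylsulfonyl)-4a,5,6,7,8,8a-hexahydronaphthalen-1(4H)-one
Product: 7 (2R,4aR,8aS)-2-ethynyl-2,5,5-trimethyl-7-(phenylsulfonyl)octahydronaphthalen-1(2H)-one, via potassium enolate 6 (not isolated)
Conditions: K-Selectride, THF, −78 °C; then TMS-EBX, TBAF, −78 °C to rt; dilute HCl
Reagents that add atoms: TMS-EBX, 1-[(trimethylsilyl)ethynyl]-1,2-benziodoxol-3(1H)-one, C[Si](C)(C)C#CI1OC(=O)c2ccccc21
Why: Conjugate reduction of the β-unsubstituted enone by K-Selectride gives the regiodefined enolate 6, which is C-alkynylated by the ethynylbenziodoxolone (electrophilic alkynylation with a hypervalent iodine reagent, fluoride freeing the terminal alkyne); the electrophile should enter axially on the rigid trans-decalin enolate, on the face of the C4a–C5 bond, which sets the quaternary centre as 2R.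

Step 4
Reactants: 7 (2R,4aR,8aS)-2-ethynyl-2,5,5-trimethyl-7-(phenylsulfonyl)octahydronaphthalen-1(2H)-one
Product: 8 (3R,5aR,9aS)-3-ethynyl-3,6,6-trimethyl-8-(phenylsulfonyl)octahydro-2-benzoxepin-1(3H)-one
Conditions: mCPBA, NaHCO3, CH2Cl2, rt
Reagents that add atoms: mCPBA, OOC(=O)c1cccc(Cl)c1
Why: Baeyer–Villiger oxidation, in which the fully substituted propargylic carbon migrates in preference to the secondary ring-fusion carbon and does so with retention, so that the ketone α-stereocentre becomes the tertiary C–O stereocentre while alkyne and sulfone are inert to the peracid.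

Step 5
Reactants: 8 (3R,5aR,9aS)-3-ethynyl-3,6,6-trimethyl-8-(phenylsulfonyl)octahydro-2-benzoxepin-1(3H)-one
Product: 10 (1S,2R)-2-[(3R)-3-hydroxy-3-methylpent-4-yn-1-yl]-3,3-dimethylcyclohexane-1-carboxylic acid, via hydroxy methyl ester 9 (not isolated)
Conditions: Mg, cat. HgCl2, MeOH, rt to 50 °C; then LiOH, H2O/THF, 50 °C; cold dilute HCl to pH 4
Reagents that add atoms: lithium hydroxide, [Li+].[OH-]
Why: Magnesium in methanol cleaves the alkyl phenyl sulfone by electron transfer (reductive desulfonylation) while the methoxide formed opens the ε-lactone, and LiOH then saponifies ester 9; the trans arrangement at C1/C2, being diequatorial, should not erode under the basic conditions.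

Step 6
Reactants: 10 (1S,2R)-2-[(3R)-3-hydroxy-3-methylpent-4-yn-1-yl]-3,3-dimethylcyclohexane-1-carboxylic acid
Product: 11 (1S,2R)-2-[(3R)-3-hydroxy-3-methylpent-4-en-1-yl]-3,3-dimethylcyclohexane-1-carboxylic acid
Conditions: H2 (1 atm), Lindlar catalyst, quinoline, EtOAc, rt
Reagents that add atoms: none
Why: Lindlar semihydrogenation of the terminal alkyne stops at the vinyl group on the poisoned catalyst and leaves the stereocentres untouched.

Step 7
Reactants: 11 (1S,2R)-2-[(3R)-3-hydroxy-3-methylpent-4-en-1-yl]-3,3-dimethylcyclohexane-1-carboxylic acid; 12 2,6-difluoro-4-methylbenzaldehyde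
Product: 13 (1S,2R)-2-[(3R)-3-(3-fluoro-2-formyl-5-methylphenoxy)-3-methylpent-4-en-1-yl]-3,3-dimethylcyclohexane-1-carboxylic acid
Conditions: KH, THF/DMF, 0 °C; then 12, 0 °C to rt; cold dilute HCl to pH 4
Reagents that add atoms: none
Why: Nucleophilic aromatic substitution, in which the tertiary potassium alkoxide (far more nucleophilic than the carboxylate) displaces one of the two fluorides ortho to the formyl group; the C–O stereocentre is retained because the oxygen, not the carbon, reacts, and the new alkoxy group deactivates the ring against a second substitution.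

Step 8
Reactants: 13 (1S,2R)-2-[(3R)-3-(3-fluoro-2-formyl-5-methylphenoxy)-3-methylpent-4-en-1-yl]-3,3-dimethylcyclohexane-1-carboxylic acid
Product: 15 (1S,2R)-2-[(3R)-3-(2-formyl-3-hydroxy-5-methylphenoxy)-3-methylpent-4-en-1-yl]-3,3-dimethylcyclohexane-1-carboxylic acid, via 2-(methylsulfonyl)ethyl aryl ether 14 (not isolated)
Conditions: 2-(methylsulfonyl)ethanol, NaH, DMF, 0 °C to rt; cold dilute HCl
Reagents that add atoms: 2-(methylsulfonyl)ethanol, CS(=O)(=O)CCO
Why: A second nucleophilic aromatic substitution by the alkoxide of 2-(methylsulfonyl)ethanol on the remaining ortho-fluoride, followed by E1cB loss of methyl vinyl sulfone from 14, unveils the phenol under mild conditions (hydroxide-equivalent SNAr).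

Step 9
Reactants: 15 (1S,2R)-2-[(3R)-3-(2-formyl-3-hydroxy-5-methylphenoxy)-3-methylpent-4-en-1-yl]-3,3-dimethylcyclohexane-1-carboxylic acid
Product: 16 (1S,2R)-2-[(3R)-3-(2-ethenyl-3-hydroxy-5-methylphenoxy)-3-methylpent-4-en-1-yl]-3,3-dimethylcyclohexane-1-carboxylic acid
Conditions: Ph3PCH3Br, KOtBu (excess), THF, 0 °C to rt; cold dilute HCl
Reagents that add atoms: methyltriphenylphosphonium bromide, C[P+](c1ccccc1)(c1ccccc1)c1ccccc1.[Br-]
Why: Wittig methylenation of the aldehyde, with excess ylide to absorb the phenol and carboxylic acid protons, should give the styrene without touching the tertiary allylic aryl ether.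

Step 10
Reactants: 16 (1S,2R)-2-[(3R)-3-(2-ethenyl-3-hydroxy-5-methylphenoxy)-3-methylpent-4-en-1-yl]-3,3-dimethylcyclohexane-1-carboxylic acid
Product: 17 (1S,2R)-2-{2-[(2R)-5-hydroxy-2,7-dimethyl-2H-chromen-2-yl]ethyl}-3,3-dimethylcyclohexane-1-carboxylic acid
Conditions: Grubbs second-generation catalyst (5 mol %), CH2Cl2, 0.01 M, 40 °C, dark
Reagents that add atoms: none
Why: Ring-closing metathesis between the styrene and the vinyl group on the quaternary ether carbon closes the 2H-pyran ring with loss of ethene; the ruthenium carbene tolerates phenol and acid, the alkene is cis by ring constraint, and the C–O stereocentre is not involved, which leaves the chromene C2 as R.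

Compound list
1 | (R)-(−)-carvone, (5R)-2-methyl-5-(prop-1-en-2-yl)cyclohex-2-en-1-one | CC1=CC[C@H](CC1=O)C(C)=C | starting material
2 | 2,3-bis(phenylsulfonyl)prop-1-ene | C=C(CS(=O)(=O)c1ccccc1)S(=O)(=O)c1ccccc1 | starting material
3 | lithium (5R)-2-methyl-5-(prop-1-en-2-yl)cyclohexa-1,5-dien-1-olate (kinetic dienolate of carvone) | [Li+].CC1=CC[C@@H](C(C)=C)C=C1[O-] | intermediate
4 | (5R,6S)-2-methyl-6-[2-(phenylsulfonyl)prop-2-en-1-yl]-5-(prop-1-en-2-yl)cyclohex-2-en-1-one | CC1=CC[C@@H](C(C)=C)[C@H](CC(=C)S(=O)(=O)c2ccccc2)C1=O | intermediate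
5 | (4aR,8aS)-2,5,5-trimethyl-7-(phenylsulfonyl)-4a,5,6,7,8,8a-hexahydronaphthalen-1(4H)-one, epimers at C7 | CC1=CC[C@@H]2[C@H](CC(S(=O)(=O)c3ccccc3)CC2(C)C)C1=O | intermediate
6 | potassium (4aR,8aS)-2,5,5-trimethyl-7-(phenylsulfonyl)-3,4,4a,5,6,7,8,8a-octahydronaphthalen-1-olate | [K+].CC1=C([O-])[C@H]2CC(S(=O)(=O)c3ccccc3)CC(C)(C)[C@@H]2CC1 | intermediate
7 | (2R,4aR,8aS)-2-ethynyl-2,5,5-trimethyl-7-(phenylsulfonyl)octahydronaphthalen-1(2H)-one | C#C[C@@]1(C)CC[C@@H]2[C@H](CC(S(=O)(=O)c3ccccc3)CC2(C)C)C1=O | intermediate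
8 | (3R,5aR,9aS)-3-ethynyl-3,6,6-trimethyl-8-(phenylsulfonyl)octahydro-2-benzoxepin-1(3H)-one | C#C[C@@]1(C)CC[C@@H]2[C@H](CC(S(=O)(=O)c3ccccc3)CC2(C)C)C(=O)O1 | intermediate
9 | methyl (1S,2R)-2-[(3R)-3-hydroxy-3-methylpent-4-yn-1-yl]-3,3-dimethylcyclohexane-1-carboxylate | C#C[C@](C)(O)CC[C@@H]1[C@@H](C(=O)OC)CCCC1(C)C | intermediate
10 | (1S,2R)-2-[(3R)-3-hydroxy-3-methylpent-4-yn-1-yl]-3,3-dimethylcyclohexane-1-carboxylic acid | C#C[C@](C)(O)CC[C@@H]1[C@@H](C(=O)O)CCCC1(C)C | intermediate
11 | (1S,2R)-2-[(3R)-3-hydroxy-3-methylpent-4-en-1-yl]-3,3-dimethylcyclohexane-1-carboxylic acid | C=C[C@](C)(O)CC[C@@H]1[C@@H](C(=O)O)CCCC1(C)C | intermediate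
12 | 2,6-difluoro-4-methylbenzaldehyde | Cc1cc(F)c(C=O)c(F)c1 | starting material
13 | (1S,2R)-2-[(3R)-3-(3-fluoro-2-formyl-5-methylphenoxy)-3-methylpent-4-en-1-yl]-3,3-dimethylcyclohexane-1-carboxylic acid | C=C[C@](C)(Oc1cc(C)cc(F)c1C=O)CC[C@@H]1[C@@H](C(=O)O)CCCC1(C)C | intermediate
14 | (1S,2R)-2-[(3R)-3-{2-formyl-5-methyl-3-[2-(methylsulfonyl)ethoxy]phenoxy}-3-methylpent-4-en-1-yl]-3,3-dimethylcyclohexane-1-carboxylic acid | C=C[C@](C)(Oc1cc(C)cc(OCCS(C)(=O)=O)c1C=O)CC[C@@H]1[C@@H](C(=O)O)CCCC1(C)C | intermediate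
15 | (1S,2R)-2-[(3R)-3-(2-formyl-3-hydroxy-5-methylphenoxy)-3-methylpent-4-en-1-yl]-3,3-dimethylcyclohexane-1-carboxylic acid | C=C[C@](C)(Oc1cc(C)cc(O)c1C=O)CC[C@@H]1[C@@H](C(=O)O)CCCC1(C)C | intermediate
16 | (1S,2R)-2-[(3R)-3-(2-ethenyl-3-hydroxy-5-methylphenoxy)-3-methylpent-4-en-1-yl]-3,3-dimethylcyclohexane-1-carboxylic acid | C=C[C@](C)(Oc1cc(C)cc(O)c1C=C)CC[C@@H]1[C@@H](C(=O)O)CCCC1(C)C | intermediate
17 | (1S,2R)-2-{2-[(2R)-5-hydroxy-2,7-dimethyl-2H-chromen-2-yl]ethyl}-3,3-dimethylcyclohexane-1-carboxylic acid | Cc1cc(O)c2c(c1)O[C@](C)(CC[C@@H]1[C@@H](C(=O)O)CCCC1(C)C)C=C2 | target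

Total step count: 10
Longest linear sequence: 10 steps, from 1 to 17

Steps most likely to fail

Step 2. The tertiary radical may be reduced to an isopropyl group, or hydrogen-atom transfer may reach the enone, before the ring closes. The fallback generates the same radical without a metal hydride. Setting out from 4, Markovnikov addition of HBr (HBr in AcOH, 0 °C) to the isopropenyl group should give the tertiary bromide (5R,6S)-5-(2-bromopropan-2-yl)-2-methyl-6-[2-(phenylsulfonyl)prop-2-en-1-yl]cyclohex-2-en-1-one F1. A tin hydride chain (Bu3SnH, AIBN, benzene, 80 °C, slow addition) should then close the same 6-endo ring onto the vinyl sulfone and come back to the route at 5.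

Step 3. The hindered, fully substituted enolate may be attacked at oxygen or oxidatively coupled by the iodine(III) reagent, so that the quaternary C–C bond is not formed. The fallback installs a vinyl group in place of the ethynyl group, using a sulfoxide as vinyl cation equivalent. Setting out from 5, the enolate 6 is trapped with phenyl vinyl sulfoxide to give (2R,4aR,8aS)-2,5,5-trimethyl-2-[2-(phenylsulfinyl)ethyl]-7-(phenylsulfonyl)octahydronaphthalen-1(2H)-one F2. Thermolysis (toluene, 110 °C, CaCO3) expels benzenesulfenic acid and gives (2R,4aR,8aS)-2-ethenyl-2,5,5-trimethyl-7-(phenylsulfonyl)octahydronaphthalen-1(2H)-one F3. A ketone-selective Baeyer–Villiger oxidation with bis(trimethylsilyl) peroxide and TMSOTf, which spares the vinyl group, gives (3R,5aR,9aS)-3-ethenyl-3,6,6-trimethyl-8-(phenylsulfonyl)octahydro-2-benzoxepin-1(3H)-one F4. Mg/MeOH then LiOH as in step 5, passing through methyl (1S,2R)-2-[(3R)-3-hydroxy-3-methylpent-4-en-1-yl]-3,3-dimethylcyclohexane-1-carboxylate F5, comes back to the route at 11, and step 6 falls away.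

Step 7. The hindered alkoxide may add reversibly to the formyl group and transfer hydride (Tishchenko-type), consuming the aldehyde faster than fluoride is displaced. The fallback changes the activating group to a nitrile, which cannot react in this way. Setting out from 11, substitution on 2,6-difluoro-4-methylbenzonitrile (KH, DMF, 0 °C to rt) should give (1S,2R)-2-[(3R)-3-(2-cyano-3-fluoro-5-methylphenoxy)-3-methylpent-4-en-1-yl]-3,3-dimethylcyclohexane-1-carboxylic acid F6. DIBAL-H (toluene, −78 °C; then dilute aqueous acid) reduces the nitrile to the aldehyde and comes back to the route at 13.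

Further compounds
F1 | step 2 | (5R,6S)-5-(2-bromopropan-2-yl)-2-methyl-6-[2-(phenylsulfonyl)prop-2-en-1-yl]cyclohex-2-en-1-one | CC1=CC[C@@H](C(C)(C)Br)[C@H](CC(=C)S(=O)(=O)c2ccccc2)C1=O
F2 | step 3 | (2R,4aR,8aS)-2,5,5-trimethyl-2-[2-(phenylsulfinyl)ethyl]-7-(phenylsulfonyl)octahydronaphthalen-1(2H)-one | O=S(CC[C@@]1(C)CC[C@@H]2[C@H](CC(S(=O)(=O)c3ccccc3)CC2(C)C)C1=O)c4ccccc4
F3 | step 3 | (2R,4aR,8aS)-2-ethenyl-2,5,5-trimethyl-7-(phenylsulfonyl)octahydronaphthalen-1(2H)-one | C=C[C@@]1(C)CC[C@@H]2[C@H](CC(S(=O)(=O)c3ccccc3)CC2(C)C)C1=O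
F4 | step 3 | (3R,5aR,9aS)-3-ethenyl-3,6,6-trimethyl-8-(phenylsulfonyl)octahydro-2-benzoxepin-1(3H)-one | C=C[C@@]1(C)CC[C@@H]2[C@H](CC(S(=O)(=O)c3ccccc3)CC2(C)C)C(=O)O1
F5 | step 3 | methyl (1S,2R)-2-[(3R)-3-hydroxy-3-methylpent-4-en-1-yl]-3,3-dimethylcyclohexane-1-carboxylate | C=C[C@](C)(O)CC[C@@H]1[C@@H](C(=O)OC)CCCC1(C)C
F6 | step 7 | (1S,2R)-2-[(3R)-3-(2-cyano-3-fluoro-5-methylphenoxy)-3-methylpent-4-en-1-yl]-3,3-dimethylcyclohexane-1-carboxylic acid | C=C[C@](C)(Oc1cc(C)cc(F)c1C#N)CC[C@@H]1[C@@H](C(=O)O)CCCC1(C)C
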